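## Structural features

The target is a flavone (rings A, C and B) in which C3 of the pyranone and O2' of ring B are bridged by a CH2–CH(O) unit. This gives a seven-membered dihydro-oxepine, ring D (C2, C3, CH2, O–CH, O, C2', C1'), fused to rings C and B. Ring A carries a chelated 5-OH, a 7-OMe and, between them at C6, an (E)-3-methylbut-1-enyl group; ring B carries a free 4'-OH. The only stereocentre is the (R)-configured O–CH of ring D, which bears a 2-hydroxypropan-2-yl group and has no stereogenic neighbour, so its configuration must come from a reagent or an auxiliary. Fragile groups are the electron-rich styrene-type alkene (acid, hydrogenation, electrophiles), the tertiary alcohol (acid), the pyranone (hard nucleophiles) and the O–CH centre, which can epimerise while the attached carbon is a carbonyl group. The real difficulty is to close the seven-membered ring and set the isolated stereocentre together, and later to functionalise C6 selectively beside C8 and an electron-rich ring B. The key step exploits two facts: the O–CH carbon is formally the alpha-carbon of an aryloxyacetic acid attached to O2', and the neighbouring CH2 is allylic to C2=C3 of ring C, so a C3–CH2–Br group can alkylate an auxiliary-bearing glycolate enolate.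

## Logic of the disconnections

27 is cut at the C6–alkenyl bond into 24 and 26. The alkene is the group least tolerant of acid, hydrogenation and electrophiles, so removing it last keeps it out of every earlier step. The forward coupling must work on an aryl iodide flanked by OH and OMe with two free phenols present; the E geometry is fixed in 26, which comes from 25 by syn-hydroboration.

24 is simplified by removing the iodine and restoring the MOM ether, through 23 to 22. Iodination is done while ring B is still a diether and ring A holds the only free phenol, which directs the electrophile to C6. The MOM group is removed from 23 before the alkene exists, so the last acidic step never meets the styrene.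

22 is cut at both C–CH3 bonds of the carbinol, leading through 21 to ester 20. 20 is traced to its benzyl ether 19, and 19 to imide 18 by exchange of the auxiliary for methoxide. The gain is that the whole carbinol comes from the acyl carbon that the key step needs anyway. The demand is that the methyl nucleophile spares C4=O; freeing the 5-OH first lets a magnesium 5-phenoxide chelate deactivate it. Direct methanolysis of 18 replaces a hydroperoxide cleavage plus esterification, saving a step and avoiding alkaline peroxide on the pyranone enone.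

18 is cut at the bond between the C3–CH2 carbon and the O–CH carbon, giving 16 (through enolate 17). This one cut opens ring D and removes the only stereocentre. The forward step needs a Z-enolate, facial control by the auxiliary, and a C3–CH2–Br electrophile. In 16 the 5-O is a benzyl ether so that no phenoxide competes, and the 4'-O is a MOM ether because it is inert to amide bases and keeps ring B deactivated for the later iodination. The bromide is made last and used at once, because a CH2–X group on C3 is activated for ionisation by O1 and sits six atoms from the O2' ether oxygen.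

16 is traced to alcohol 15 (C–Br to C–OH), and 15 is cut at the O2'–CH2 bond into phenol 12 and bromoacetyl imide 14, which comes from 13. This attaches the complete glycolate-auxiliary unit in one Williamson step. The phenol must be capped before the C3–CH2OH is activated; otherwise the 2'-OH would close a six-membered ether.

12 is traced to its allyl ether 11, and 11 is cut at the C3–CH2OH bond to flavone 9 (through 10). C3–H is the only position on the pyranone and can be lithiated, so one carbon is added without changing the flavone synthesis. The forward step must trap the 3-lithio species at −78 °C before it ring-opens.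

9 is cut at O1–C2 to diketone 8, and 8 at the CH2–C(=O) bond into ketone 6 and acid 4 (activated as 7). This is the standard flavone disconnection and joins rings A and B convergently. The cyclodehydration must be mild enough to keep the MOM ether.

6 comes from 5 by mono-benzylation, which uses the symmetry of 5 and puts the 5-O-benzyl group in place before the flavone is made. 4 comes from 1 through 2 and 3, using the lower reactivity of the hydrogen-bonded 2-OH to place MOM on O4 and allyl on O2.

## Other disconnections considered

Alternative 1: Ring A is cut at C4a–C8a and unfolded into a polyketide chain masked as a 4-methoxy-2-pyranone, A2, whose C6–CH2 is acylated by the benzoxepine unit that already holds ring D, the stereocentre and the carbinol. In the forward step Mg(OMe)2 in methanol would open the lactone to a magnesium-chelated methoxy-dioxo ester, and the CH2 between the two ketones would attack the ester carbonyl (Claisen mode) to give the bridged dihydroxy-methoxychalcone A1.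
- In its favour: the 5-OH/7-OMe pattern arises without ambiguity, and ring A of A1 is symmetric, so closure of ring C cannot go wrong regiochemically. The stereocentre is never alpha to a carbonyl group; on this point it is better than the chosen plan, where the centre is epimerisable from 18 to 21.
- Against it here: the step builds only ring A, which the chosen plan buys in 5. Ring D and the stereocentre would still need a separate asymmetric construction on the benzoxepine. The enone of A2 is exposed to methoxide, and aldol-mode cyclisation competes. A1 still needs an oxidative O1–C2 closure to reach 22.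
- Comparison: it is equal to the chosen plan on the C6 problem, since the same iodination and coupling follow. It is judged longer overall.

Alternative 2: Ring A is cut at C4a–C5, C5–C6 and C7–C8 (C8–C8a arises by the 1,2-shift) and assembled on a finished pyranone. Irradiation of the diazoacetyl pyranone A4 would give a vinylketene by Wolff rearrangement. This would add the ynol ether A5 in a [2+2] step, and heating would drive four-electron ring opening, six-electron closure and tautomerisation to phenol A3.
- In its favour: 5-OH, the C6 alkenyl group and 7-OMe are placed in one operation with regiochemistry fixed by ketene and ynol ether polarity. This is better than the chosen plan, which depends on a site-selective iodination. The route is convergent, and only two deprotections follow.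
- Against it here: A4 must already contain ring D and the stereocentre, so the central problem is moved, not solved. 4-Pyranones have their own photochemistry. A5 is a sensitive enynyl ether whose alkene may compete with the alkyne and may isomerise under light. The final acidic removal of the silyl and MOM groups would be done with the styrene present, which the chosen plan avoids.
- Comparison: the step count is probably similar, with more unproven steps.

Alternative 3: The cut is C2–C1'. The 3-alkylchromone A7, which carries the (R)-O–CH, the carbinol and a 2-bromo-5-(methoxymethoxy)phenyl ether, would undergo oxidative addition of zerovalent palladium into C–Br (Pd(OAc)2, PCy3·HBF4, K2CO3, pivalic acid). Carboxylate-assisted palladation of C2–H and reductive elimination would give A6, which is identical with 22.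
- In its favour: the stereocentre could come from a catalytic asymmetric epoxidation of a 3-prenylchromone and opening by the bromophenoxide at the less substituted carbon, which gives the carbinol directly. No auxiliary and no Grignard addition beside an epimerisable centre are needed. On stereocontrol it is at least equal, and on step count to 22 it is the better.
- Against it here: C2–H of a chromone is an enol-ether-type position, and a seven-membered closure needs an eight-membered palladacycle. The free tertiary alcohol can undergo six-membered C–O coupling, and the 5-OH, Heck-type insertion into C2=C3 and hydrodebromination also compete.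
- Comparison: the chosen plan makes C2–C1' by a robust flavone synthesis and takes its risk in an SN2 alkylation; this alternative reverses which bond is risky. Both end with the same C6 chemistry.

Key step: step 11

Assumption: 14 is prepared from 13 and monomeric formaldehyde is generated by cracking paraformaldehyde; the descriptors were re-derived as (4S) for the auxiliary in 13–18 and (R) for the ring-D CH from 18 to 27 (OAr > acyl or CMe2OH > CH2 > H throughout), and no structure needed correction.

## Route

Step 1
Reactants: 1 methyl 2,4-dihydroxybenzoate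
Product: 2 methyl 2-hydroxy-4-(methoxymethoxy)benzoate
Conditions: MOMCl (1.1 equiv), K2CO3, acetone, 0 °C to rt
Reagents that add atoms: chloromethyl methyl ether, COCCl
Why: Williamson-type O-alkylation; the 2-OH is hydrogen-bonded to the ester carbonyl and much less nucleophilic, so the 4-OH should react selectively.

Step 2
Reactants: 2 methyl 2-hydroxy-4-(methoxymethoxy)benzoate
Product: 4 4-(methoxymethoxy)-2-(prop-2-en-1-yloxy)benzoic acid, via allyl ether methyl ester 3 (not isolated)
Conditions: allyl bromide, K2CO3, DMF, 60 °C; then aq NaOH, MeOH, 60 °C; cold dilute HCl to pH 3, extract at once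
Reagents that add atoms: allyl bromide, C=CCBr; sodium hydroxide, [Na+].[OH-]
Why: Williamson etherification of the remaining phenol followed by ester saponification in the same pot; brief cold acidification to pH 3 should not touch the aryl MOM ether.

Step 3
Reactants: 5 1-(2,6-dihydroxy-4-methoxyphenyl)ethanone
Product: 6 1-[2-(benzyloxy)-6-hydroxy-4-methoxyphenyl]ethanone
Conditions: BnBr (1.05 equiv), K2CO3 (1.1 equiv), acetone, reflux
Reagents that add atoms: benzyl bromide, BrCc1ccccc1
Why: Williamson mono-benzylation; the two hydroxyls of 5 are equivalent, and after the first alkylation the remaining one is chelated to the ketone and resists a second alkylation.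

Step 4
Reactants: 4 4-(methoxymethoxy)-2-(prop-2-en-1-yloxy)benzoic acid; 6 1-[2-(benzyloxy)-6-hydroxy-4-methoxyphenyl]ethanone
Product: 8 1-[2-(benzyloxy)-6-hydroxy-4-methoxyphenyl]-3-[4-(methoxymethoxy)-2-(prop-2-en-1-yloxy)phenyl]propane-1,3-dione, via acid chloride 7 (not isolated)
Conditions: 4, 1-chloro-N,N,2-trimethylprop-1-en-1-amine, CH2Cl2, 0 °C to rt; 6, LiN(SiMe3)2 (3.2 equiv), THF, −78 °C; add 7, −78 °C to rt; aq NH4Cl
Reagents that add atoms: none
Why: One-pot variant of the Baker–Venkataraman synthesis: the phenoxide-enolate dianion of 6 is acylated at carbon (or at oxygen followed by acyl shift) and the third equivalent of base holds the product as its enolate. The acid chloride is made under neutral conditions so that no HCl meets the MOM ether.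

Step 5
Reactants: 8 1-[2-(benzyloxy)-6-hydroxy-4-methoxyphenyl]-3-[4-(methoxymethoxy)-2-(prop-2-en-1-yloxy)phenyl]propane-1,3-dione
Product: 9 5-(benzyloxy)-7-methoxy-2-[4-(methoxymethoxy)-2-(prop-2-en-1-yloxy)phenyl]-4H-chromen-4-one
Conditions: camphorsulfonic acid (10 mol%), toluene, 4 Å MS, 60 °C
Reagents that add atoms: none
Why: Acid-catalysed cyclodehydration (second stage of the Baker–Venkataraman flavone synthesis); loss of water passes through an oxocarbenium ion stabilised by O1 and the 2,4-dialkoxyphenyl group, so a weak anhydrous acid should suffice and spare the MOM ether.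

Step 6
Reactants: 9 5-(benzyloxy)-7-methoxy-2-[4-(methoxymethoxy)-2-(prop-2-en-1-yloxy)phenyl]-4H-chromen-4-one
Product: 11 5-(benzyloxy)-3-(hydroxymethyl)-7-methoxy-2-[4-(methoxymethoxy)-2-(prop-2-en-1-yloxy)phenyl]-4H-chromen-4-one, via 3-lithioflavone 10 (not isolated)
Conditions: LiN(iPr)2 (1.2 equiv), THF, −78 °C, 15 min; CH2O (gas), −78 °C; aq NH4Cl
Reagents that add atoms: formaldehyde, C=O
Why: Carbonyl-directed lithiation of flavone C3–H (a known reaction of flavones with lithium amides at −78 °C) followed by addition of the vinyl-lithium to formaldehyde. The species is trapped cold because 3-lithiochromones ring-open on warming.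

Step 7
Reactants: 11 5-(benzyloxy)-3-(hydroxymethyl)-7-methoxy-2-[4-(methoxymethoxy)-2-(prop-2-en-1-yloxy)phenyl]-4H-chromen-4-one
Product: 12 5-(benzyloxy)-3-(hydroxymethyl)-2-[2-hydroxy-4-(methoxymethoxy)phenyl]-7-methoxy-4H-chromen-4-one
Conditions: Pd(PPh3)4 (3 mol%), morpholine, THF, rt; base-washed silica
Reagents that add atoms: none
Why: Tsuji–Trost deallylation: zerovalent palladium ionises the aryl allyl ether and morpholine takes the allyl group; benzyl and MOM ethers and the unactivated allylic alcohol are inert, and acid is avoided because 12 can cyclise to a six-membered ether.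

Step 8
Reactants: 13 (4S)-4-benzyl-1,3-oxazolidin-2-one
Product: 14 (4S)-4-benzyl-3-(bromoacetyl)-1,3-oxazolidin-2-one
Conditions: n-BuLi (1.0 equiv), THF, −78 °C; BrCH2COBr, −78 to 0 °C
Reagents that add atoms: bromoacetyl bromide, BrCC(Br)=O
Why: Standard N-acylation of the lithiated oxazolidinone; the acyl bromide reacts far faster than the alkyl bromide.

Step 9
Reactants: 12 5-(benzyloxy)-3-(hydroxymethyl)-2-[2-hydroxy-4-(methoxymethoxy)phenyl]-7-methoxy-4H-chromen-4-one; 14 (4S)-4-benzyl-3-(bromoacetyl)-1,3-oxazolidin-2-one
Product: 15 5-(benzyloxy)-3-(hydroxymethyl)-7-methoxy-2-[4-(methoxymethoxy)-2-{2-oxo-2-[(4S)-4-benzyl-2-oxo-1,3-oxazolidin-3-yl]ethoxy}phenyl]-4H-chromen-4-one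
Conditions: K2CO3 (1.5 equiv), MeCN, 0 °C to rt
Reagents that add atoms: none
Why: Williamson ether synthesis at an alpha-halo carbonyl carbon, a fast SN2 site; only the phenol is deprotonated by carbonate, so the primary alcohol stays free.

Step 10
Reactants: 15 5-(benzyloxy)-3-(hydroxymethyl)-7-methoxy-2-[4-(methoxymethoxy)-2-{2-oxo-2-[(4S)-4-benzyl-2-oxo-1,3-oxazolidin-3-yl]ethoxy}phenyl]-4H-chromen-4-one
Product: 16 5-(benzyloxy)-3-(bromomethyl)-7-methoxy-2-[4-(methoxymethoxy)-2-{2-oxo-2-[(4S)-4-benzyl-2-oxo-1,3-oxazolidin-3-yl]ethoxy}phenyl]-4H-chromen-4-one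
Conditions: CBr4, PPh3, CH2Cl2, 0 °C; quick filtration through base-washed silica; used at once
Reagents that add atoms: carbon tetrabromide, BrC(Br)(Br)Br
Why: Appel reaction of a primary allylic alcohol under neutral conditions, which the imide, MOM and benzyl groups tolerate. The bromide is not stored because the CH2–Br group is activated for ionisation by O1.

Step 11
Reactants: 16 5-(benzyloxy)-3-(bromomethyl)-7-methoxy-2-[4-(methoxymethoxy)-2-{2-oxo-2-[(4S)-4-benzyl-2-oxo-1,3-oxazolidin-3-yl]ethoxy}phenyl]-4H-chromen-4-one
Product: 18 ring-D-closed imide: 5-benzyloxy-7-methoxy-4'-(methoxymethoxy)flavone bridged from C3 to O2' by CH2–CH[C(=O)Xc] with (R) configuration at the ring-D CH and Xc = (4S)-4-benzyl-2-oxo-1,3-oxazolidin-3-yl, via sodium Z-enolate 17 (not isolated)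
Conditions: NaN(SiMe3)2 (1.05 equiv, slow addition), THF (0.01 M), −78 °C then −45 °C; AcOH quench at −45 °C
Reagents that add atoms: none
Why: Proposed new method: NaN(SiMe3)2 removes an alpha-proton of the aryloxyacetyl imide to give the sodium-chelated Z-enolate 17, whose alpha-carbon displaces bromide from the C3–CH2Br group of the same molecule in an SN2 step; the closest known reaction type is the intermolecular alkylation of oxazolidinone glycolate sodium enolates with allylic halides, and ring-forming alkylations of omega-halo acyl oxazolidinones are known for smaller rings, but not a seven-membered aryl-ether-tethered case. Ring D closes in the 7-exo-tet mode with the enolate C=C outside the ring, and the four sp2 atoms C3, C2, C1' and C2' hold the two ends close. The new stereocentre is controlled by the (4S)-benzyl group, which blocks one face of the chelated enolate so that the CH2 carbon bonds to the other face, the sense that gives (R) at an alpha-aryloxy carbon. The step needs C- over O-alkylation (seven- against nine-membered ring), intra- over intermolecular reaction (high dilution), and reaction below about −40 °C, where the enolate should not yet fragment to ketene and oxazolidinone anion. The 5-O-benzyl ether keeps a competing phenoxide out of the medium, the electrophile is primary and cannot eliminate, and about one equivalent of base is used so that the more hindered alpha-proton of the product is not removed.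

Step 12
Reactants: 18 ring-D-closed (R)-imide
Product: 19 methyl ester: 5-benzyloxy-7-methoxy-4'-(methoxymethoxy)flavone bridged from C3 to O2' by CH2–CH(CO2CH3) with (R) configuration at the ring-D CH
Conditions: MeMgBr (2.5 equiv) in MeOH (gives MeOMgBr), THF, 0 °C; aq NH4Cl
Reagents that add atoms: methanol, CO
Why: Transesterification of an N-acyl oxazolidinone by magnesium methoxide at the exocyclic carbonyl, a standard auxiliary cleavage that releases 13. It is a weak base at 0 °C, which limits epimerisation, and it avoids alkaline peroxide on the pyranone enone.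

Step 13
Reactants: 19 (R)-methyl ester with 5-O-benzyl group
Product: 20 (R)-methyl ester with free 5-OH: 5-hydroxy-7-methoxy-4'-(methoxymethoxy)flavone bridged from C3 to O2' by CH2–CH(CO2CH3)
Conditions: H2 (1 atm), 10% Pd/C, EtOAc, rt
Reagents that add atoms: none
Why: Hydrogenolysis of the benzyl ether; the tetrasubstituted, vinylogous-ester C2=C3 bond, the MOM ether and the non-benzylic C–O bond at the stereocentre should not be reduced.

Step 14
Reactants: 20 (R)-methyl ester with free 5-OH
Product: 22 (R)-tertiary alcohol: 5-hydroxy-7-methoxy-4'-(methoxymethoxy)flavone bridged from C3 to O2' by CH2–CH[C(CH3)2OH], via methyl ketone 21 (not isolated)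
Conditions: MeMgBr (5 equiv), THF, −40 to 0 °C; aq NH4Cl
Reagents that add atoms: methylmagnesium bromide, C[Mg]Br
Why: Double Grignard addition to an alpha-alkoxy ester, which is activated by chelation; the first equivalent forms the magnesium 5-phenoxide, whose chelate with C4=O makes the pyranone carbonyl a poor electrophile. Low temperature keeps addition faster than enolisation at the stereocentre.

Step 15
Reactants: 22 (R)-tertiary alcohol with 4'-O-MOM group
Product: 23 6-iodo derivative of 22: 5-hydroxy-6-iodo-7-methoxy-4'-(methoxymethoxy) compound with (R) ring-D CH bearing C(CH3)2OH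
Conditions: BnMe3N·ICl2 (1.05 equiv), CaCO3, CH2Cl2/MeOH, rt
Reagents that add atoms: benzyltrimethylammonium dichloroiodate, C[N+](C)(C)Cc1ccccc1.Cl[I-]Cl
Why: Electrophilic aromatic iodination; ring A is the only ring with a free phenol and three oxygen donors, and this reagent is known to iodinate 5-hydroxy-7-alkoxyflavones at C6, ortho to the chelated hydroxyl. CaCO3 takes up HCl, so the MOM ether and the tertiary alcohol should survive.

Step 16
Reactants: 23 6-iodo-4'-O-MOM tertiary alcohol
Product: 24 6-iodo diphenol: 5,4'-dihydroxy-6-iodo-7-methoxyflavone bridged from C3 to O2' by CH2–CH[C(CH3)2OH] with (R) configuration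
Conditions: 3 M aq HCl, MeOH, 45 °C
Reagents that add atoms: none
Why: Acid-catalysed acetal exchange removes the MOM group as dimethoxymethane; it is done before the alkene is introduced, and the tertiary alcohol beta to an ether oxygen ionises only reluctantly under these conditions.

Step 17
Reactants: 25 3-methylbut-1-yne
Product: 26 (E)-4,4,5,5-tetramethyl-2-(3-methylbut-1-en-1-yl)-1,3,2-dioxaborolane
Conditions: pinacolborane, Zr(C5H5)2(H)Cl (5 mol%), Et3N (10 mol%), sealed tube, 50 °C
Reagents that add atoms: pinacolborane, CC1(C)OBOC1(C)C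
Why: Zirconium-catalysed syn-hydroboration of a terminal alkyne, which places boron at the terminal carbon and gives only the E-alkenylboronate.

Step 18
Reactants: 24 6-iodo diphenol; 26 (E)-4,4,5,5-tetramethyl-2-(3-methylbut-1-en-1-yl)-1,3,2-dioxaborolane
Product: 27 target CNP0216454.1: 5,4'-dihydroxy-7-methoxy-6-[(E)-3-methylbut-1-en-1-yl]flavone bridged from C3 to O2' by CH2–CH[C(CH3)2OH] with (R) configuration
Conditions: PdCl2(dppf) (5 mol%), K2CO3 (3 equiv), 1,4-dioxane/H2O, 80 °C, degassed
Reagents that add atoms: none
Why: Suzuki–Miyaura coupling of an aryl iodide with an alkenylboronate, which proceeds with retention of alkene geometry and tolerates free phenols and the tertiary alcohol. The mildly basic medium does not endanger the stereocentre or the new styrene.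

## Compound list

1 | methyl 2,4-dihydroxybenzoate | COC(=O)c1ccc(O)cc1O | starting material
2 | methyl 2-hydroxy-4-(methoxymethoxy)benzoate | COC(=O)c1ccc(OCOC)cc1O | intermediate
3 | methyl 4-(methoxymethoxy)-2-(prop-2-en-1-yloxy)benzoate (not isolated) | COC(=O)c1ccc(OCOC)cc1OCC=C | intermediate
4 | 4-(methoxymethoxy)-2-(prop-2-en-1-yloxy)benzoic acid | OC(=O)c1ccc(OCOC)cc1OCC=C | intermediate
5 | 1-(2,6-dihydroxy-4-methoxyphenyl)ethanone (2',6'-dihydroxy-4'-methoxyacetophenone) | CC(=O)c1c(O)cc(OC)cc1O | starting material
6 | 1-[2-(benzyloxy)-6-hydroxy-4-methoxyphenyl]ethanone | CC(=O)c1c(O)cc(OC)cc1OCc1ccccc1 | intermediate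
7 | 4-(methoxymethoxy)-2-(prop-2-en-1-yloxy)benzoyl chloride (not isolated) | ClC(=O)c1ccc(OCOC)cc1OCC=C | intermediate
8 | 1-[2-(benzyloxy)-6-hydroxy-4-methoxyphenyl]-3-[4-(methoxymethoxy)-2-(prop-2-en-1-yloxy)phenyl]propane-1,3-dione | COc1cc(O)c(C(=O)CC(=O)c2ccc(OCOC)cc2OCC=C)c(OCc2ccccc2)c1 | intermediate
9 | 5-(benzyloxy)-7-methoxy-2-[4-(methoxymethoxy)-2-(prop-2-en-1-yloxy)phenyl]-4H-chromen-4-one | COc1cc2oc(-c3ccc(OCOC)cc3OCC=C)cc(=O)c2c(OCc4ccccc4)c1 | intermediate
10 | 3-lithio derivative of 9 (not isolated) | COc1cc2oc(-c3ccc(OCOC)cc3OCC=C)c([Li])c(=O)c2c(OCc4ccccc4)c1 | intermediate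
11 | 5-(benzyloxy)-3-(hydroxymethyl)-7-methoxy-2-[4-(methoxymethoxy)-2-(prop-2-en-1-yloxy)phenyl]-4H-chromen-4-one | COc1cc2oc(-c3ccc(OCOC)cc3OCC=C)c(CO)c(=O)c2c(OCc4ccccc4)c1 | intermediate
12 | 5-(benzyloxy)-3-(hydroxymethyl)-2-[2-hydroxy-4-(methoxymethoxy)phenyl]-7-methoxy-4H-chromen-4-one | COc1cc2oc(-c3ccc(OCOC)cc3O)c(CO)c(=O)c2c(OCc4ccccc4)c1 | intermediate
13 | (4S)-4-benzyl-1,3-oxazolidin-2-one | O=C1N[C@@H](Cc2ccccc2)CO1 | starting material
14 | (4S)-4-benzyl-3-(bromoacetyl)-1,3-oxazolidin-2-one | O=C(CBr)N1C(=O)OC[C@@H]1Cc1ccccc1 | intermediate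
15 | 5-(benzyloxy)-3-(hydroxymethyl)-7-methoxy-2-[4-(methoxymethoxy)-2-{2-oxo-2-[(4S)-4-benzyl-2-oxo-1,3-oxazolidin-3-yl]ethoxy}phenyl]-4H-chromen-4-one | COc1cc2oc(-c3ccc(OCOC)cc3OCC(=O)N4C(=O)OC[C@@H]4Cc5ccccc5)c(CO)c(=O)c2c(OCc6ccccc6)c1 | intermediate
16 | 5-(benzyloxy)-3-(bromomethyl)-7-methoxy-2-[4-(methoxymethoxy)-2-{2-oxo-2-[(4S)-4-benzyl-2-oxo-1,3-oxazolidin-3-yl]ethoxy}phenyl]-4H-chromen-4-one | COc1cc2oc(-c3ccc(OCOC)cc3OCC(=O)N4C(=O)OC[C@@H]4Cc5ccccc5)c(CBr)c(=O)c2c(OCc6ccccc6)c1 | intermediate
17 | sodium Z-enolate of 16 (aryloxy and ONa cis; not isolated) | COc1cc2oc(-c3ccc(OCOC)cc3O/C=C(\O[Na])N4C(=O)OC[C@@H]4Cc5ccccc5)c(CBr)c(=O)c2c(OCc6ccccc6)c1 | intermediate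
18 | ring-D-closed imide, (R) at the ring-D CH, (4S) auxiliary, 5-OBn, 7-OMe, 4'-OMOM | COc1cc2oc3c(c(=O)c2c(OCc4ccccc4)c1)C[C@H](C(=O)N5C(=O)OC[C@@H]5Cc6ccccc6)Oc7cc(OCOC)ccc7-3 | intermediate
19 | (R)-methyl ester, 5-OBn, 7-OMe, 4'-OMOM | COc1cc2oc3c(c(=O)c2c(OCc4ccccc4)c1)C[C@H](C(=O)OC)Oc5cc(OCOC)ccc5-3 | intermediate
20 | (R)-methyl ester, 5-OH, 7-OMe, 4'-OMOM | COc1cc2oc3c(c(=O)c2c(O)c1)C[C@H](C(=O)OC)Oc4cc(OCOC)ccc4-3 | intermediate
21 | (R)-methyl ketone, 5-OH, 7-OMe, 4'-OMOM (not isolated) | COc1cc2oc3c(c(=O)c2c(O)c1)C[C@H](C(C)=O)Oc4cc(OCOC)ccc4-3 | intermediate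
22 | (R)-tertiary alcohol [ring-D CH bears C(CH3)2OH], 5-OH, 7-OMe, 4'-OMOM | COc1cc2oc3c(c(=O)c2c(O)c1)C[C@H](C(C)(C)O)Oc4cc(OCOC)ccc4-3 | intermediate
23 | 6-iodo derivative of 22 | COc1cc2oc3c(c(=O)c2c(O)c1I)C[C@H](C(C)(C)O)Oc4cc(OCOC)ccc4-3 | intermediate
24 | 6-iodo-5,4'-dihydroxy compound (MOM removed from 23) | COc1cc2oc3c(c(=O)c2c(O)c1I)C[C@H](C(C)(C)O)Oc4cc(O)ccc4-3 | intermediate
25 | 3-methylbut-1-yne | CC(C)C#C | starting material
26 | (E)-4,4,5,5-tetramethyl-2-(3-methylbut-1-en-1-yl)-1,3,2-dioxaborolane | CC(C)/C=C/B1OC(C)(C)C(C)(C)O1 | intermediate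
27 | CNP0216454.1, (R)-configured oxepino-flavone with 5-OH, 6-[(E)-3-methylbut-1-enyl], 7-OMe, 4'-OH and C(CH3)2OH on the ring-D CH | COc1cc2oc3c(c(=O)c2c(O)c1/C=C/C(C)C)C[C@H](C(C)(C)O)Oc1cc(O)ccc1-3 | target

## Step count and risks

Total: 18 steps. Longest linear sequence: 15 steps (1, 2, 4, 5, 6, 7, 9, 10, 11, 12, 13, 14, 15, 16, 18, from compound 1).

Least certain steps:

1. Step 11 (key step).
   - Risk: decay of the enolate before ring closure (fragmentation to ketene and oxazolidinone anion on warming) or intermolecular alkylation, because a seven-membered transition state is slower than the intermolecular allylations on which the method rests. Facial selectivity may also erode, since the tether restricts the approach of the electrophile.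
   - Fallback (known reactions only), setting out from 11:
     - Appel bromination would give 5-(benzyloxy)-3-(bromomethyl)-7-methoxy-2-[4-(methoxymethoxy)-2-(prop-2-en-1-yloxy)phenyl]-4H-chromen-4-one F1.
     - The sodium enolate of (4R)-4-benzyl-3-{[(4-methoxybenzyl)oxy]acetyl}-1,3-oxazolidin-2-one F2 (from N-acylation of the (R)-oxazolidinone) would be alkylated intermolecularly by F1 to the (2S)-alkoxy imide F3.
     - MeOMgBr would give the (2S)-methyl ester F4, and DDQ would remove the 4-methoxybenzyl group to give the (2S)-hydroxy ester F5.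
     - Pd(PPh3)4 and morpholine would free the 2'-phenol, giving the phenol hydroxy ester F6.
     - An intramolecular Mitsunobu etherification (PPh3, DIAD, dilute toluene) would close ring D with inversion and rejoin the route at 19.

2. Step 6.
   - Risk: ring opening of the 3-lithio species by loss of the O1 phenoxide, or incomplete trapping by gaseous formaldehyde, since the anion is only stable cold and formaldehyde delivery is hard to control.
   - Fallback, setting out from 8:
     - N-bromosuccinimide (CH2Cl2, 0 °C) would brominate the activated methylene to the 2-bromo-1,3-diketone F7.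
     - The cyclodehydration of step 5 would give 5-(benzyloxy)-3-bromo-7-methoxy-2-[4-(methoxymethoxy)-2-(prop-2-en-1-yloxy)phenyl]-4H-chromen-4-one F8.
     - Stille coupling with Bu3SnCH2OH (Pd(PPh3)4, 1,4-dioxane, 90 °C) would rejoin the route at 11.

3. Step 15.
   - Risk: poor site selectivity. Iodination of ring B at C3' or C5' is the most likely leak, because ring B is a resorcinol diether; C8 is a second possibility.
   - Fallback, setting out from 22:
     - HCl in MeOH would remove the MOM group to give the 5,4'-dihydroxy carbinol F9.
     - Ac2O and pyridine (1.1 equiv, 0 °C) would acylate only the unchelated 4'-OH, giving the 4'-acetate F10, in which ring B is deactivated.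
     - The same iodination would give the 6-iodo 4'-acetate F11.
     - K2CO3 in MeOH would rejoin the route at 24.

4. Step 14.
   - Risk: epimerisation by enolisation of the ester or of ketone 21 by the basic Grignard reagent, or addition to C4=O if the phenoxide chelate protects less well than expected.
   - Fallback, setting out from 20:
     - MeNH(OMe)·HCl and i-PrMgCl (THF, −20 °C) would give the N-methoxy-N-methylamide F12.
     - One addition of MeMgBr would stop at the chelated adduct and rejoin the route at 21, now isolated.
     - A separate addition of MeMgBr to 21 at −78 °C would give 22.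

5. Step 5.
   - Risk: loss of the MOM group during cyclodehydration, since both processes are acid-catalysed.
   - Fallback, setting out from 8:
     - Aqueous HCl in MeOH at 50 °C would deliberately cyclise and cleave the MOM group to give 5-(benzyloxy)-2-[4-hydroxy-2-(prop-2-en-1-yloxy)phenyl]-7-methoxy-4H-chromen-4-one F13.
     - MOMCl and i-Pr2NEt would put the MOM group back on the only free hydroxyl and rejoin the route at 9.

## Further compounds

F1 | step 11 | 5-(benzyloxy)-3-(bromomethyl)-7-methoxy-2-[4-(methoxymethoxy)-2-(prop-2-en-1-yloxy)phenyl]-4H-chromen-4-one | COc1cc2oc(-c3ccc(OCOC)cc3OCC=C)c(CBr)c(=O)c2c(OCc4ccccc4)c1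
F2 | step 11 | (4R)-4-benzyl-3-{[(4-methoxybenzyl)oxy]acetyl}-1,3-oxazolidin-2-one | COc1ccc(COCC(=O)N2C(=O)OC[C@H]2Cc2ccccc2)cc1
F3 | step 11 | (4R)-4-benzyl-3-[(2S)-2-[(4-methoxybenzyl)oxy]-3-(flavon-3-yl)propanoyl]-1,3-oxazolidin-2-one, flavon-3-yl = 5-(benzyloxy)-7-methoxy-2-[4-(methoxymethoxy)-2-(prop-2-en-1-yloxy)phenyl]-4-oxo-4H-chromen-3-yl | COc1cc2oc(-c3ccc(OCOC)cc3OCC=C)c(C[C@H](OCc4ccc(OC)cc4)C(=O)N5C(=O)OC[C@H]5Cc6ccccc6)c(=O)c2c(OCc7ccccc7)c1
F4 | step 11 | methyl (2S)-2-[(4-methoxybenzyl)oxy]-3-(flavon-3-yl)propanoate, flavon-3-yl as in F3 | COc1cc2oc(-c3ccc(OCOC)cc3OCC=C)c(C[C@H](OCc4ccc(OC)cc4)C(=O)OC)c(=O)c2c(OCc5ccccc5)c1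
F5 | step 11 | methyl (2S)-2-hydroxy-3-(flavon-3-yl)propanoate, flavon-3-yl as in F3 | COc1cc2oc(-c3ccc(OCOC)cc3OCC=C)c(C[C@H](O)C(=O)OC)c(=O)c2c(OCc4ccccc4)c1
F6 | step 11 | methyl (2S)-3-{5-(benzyloxy)-2-[2-hydroxy-4-(methoxymethoxy)phenyl]-7-methoxy-4-oxo-4H-chromen-3-yl}-2-hydroxypropanoate | COc1cc2oc(-c3ccc(OCOC)cc3O)c(C[C@H](O)C(=O)OC)c(=O)c2c(OCc4ccccc4)c1
F7 | step 6 | 1-[2-(benzyloxy)-6-hydroxy-4-methoxyphenyl]-2-bromo-3-[4-(methoxymethoxy)-2-(prop-2-en-1-yloxy)phenyl]propane-1,3-dione | COc1cc(O)c(C(=O)C(Br)C(=O)c2ccc(OCOC)cc2OCC=C)c(OCc2ccccc2)c1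
F8 | step 6 | 5-(benzyloxy)-3-bromo-7-methoxy-2-[4-(methoxymethoxy)-2-(prop-2-en-1-yloxy)phenyl]-4H-chromen-4-one | COc1cc2oc(-c3ccc(OCOC)cc3OCC=C)c(Br)c(=O)c2c(OCc4ccccc4)c1
F9 | step 15 | (R)-tertiary alcohol with free 5-OH and 4'-OH (MOM removed from 22) | COc1cc2oc3c(c(=O)c2c(O)c1)C[C@H](C(C)(C)O)Oc4cc(O)ccc4-3
F10 | step 15 | 4'-O-acetate of F9 | COc1cc2oc3c(c(=O)c2c(O)c1)C[C@H](C(C)(C)O)Oc4cc(OC(C)=O)ccc4-3
F11 | step 15 | 6-iodo derivative of F10 | COc1cc2oc3c(c(=O)c2c(O)c1I)C[C@H](C(C)(C)O)Oc4cc(OC(C)=O)ccc4-3
F12 | step 14 | (R)-N-methoxy-N-methylamide corresponding to ester 20 | COc1cc2oc3c(c(=O)c2c(O)c1)C[C@H](C(=O)N(C)OC)Oc4cc(OCOC)ccc4-3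
F13 | step 5 | 5-(benzyloxy)-2-[4-hydroxy-2-(prop-2-en-1-yloxy)phenyl]-7-methoxy-4H-chromen-4-one | COc1cc2oc(-c3ccc(O)cc3OCC=C)cc(=O)c2c(OCc4ccccc4)c1
A1 | alternative 1 | ring-D-bridged 2',6'-dihydroxy-4'-methoxychalcone with (R) O–CH, carbinol and MOM ether | COc1cc(O)c(C(=O)C2=Cc3ccc(OCOC)cc3O[C@@H](C(C)(C)O)C2)c(O)c1
A2 | alternative 1 | 4-methoxy-6-(2-oxoethyl)-2H-pyran-2-one whose ketone carbon carries the (2R)-2-(2-hydroxypropan-2-yl)-8-(methoxymethoxy)-2,3-dihydro-1-benzoxepin-4-yl group | COc1cc(=O)oc(CC(=O)C2=Cc3ccc(OCOC)cc3O[C@@H](C(C)(C)O)C2)c1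
A3 | alternative 2 | target with tertiary O-triethylsilyl and 4'-O-MOM groups | COc1cc2oc3c(c(=O)c2c(O)c1/C=C/C(C)C)C[C@H](C(C)(C)O[Si](CC)(CC)CC)Oc4cc(OCOC)ccc4-3
A4 | alternative 2 | tricyclic 4-pyranone (rings C, D, B; (R) O–CH; O-triethylsilyl carbinol; MOM ether) with a diazoacetyl group on the pyranone carbon next to O1 | [N-]=[N+]=CC(=O)c1cc(=O)c2c(o1)-c1ccc(OCOC)cc1O[C@@H](C(C)(C)O[Si](CC)(CC)CC)C2
A5 | alternative 2 | (E)-1-methoxy-5-methylhex-3-en-1-yne | COC#C/C=C/C(C)C
A6 | alternative 3 | 4'-O-MOM tetracycle lacking only the C6 alkenyl group (identical with 22) | COc1cc2oc3c(c(=O)c2c(O)c1)C[C@H](C(C)(C)O)Oc4cc(OCOC)ccc4-3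
A7 | alternative 3 | 3-[(2R)-2-[2-bromo-5-(methoxymethoxy)phenoxy]-3-hydroxy-3-methylbutyl]-5-hydroxy-7-methoxy-4H-chromen-4-one | COc1cc2occ(C[C@H](C(C)(C)O)Oc3cc(OCOC)ccc3Br)c(=O)c2c(O)c1
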